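The readings are simulated with constants of no real substance, noise included.

Take the ratio of starting complex to complex with one exchanged at the moment the latter stands highest: there its gain equals its loss, so the ratio says how many times faster, molecule for molecule, complex with one exchanged is lost than starting complex is. Call it the loss ratio κ, an apparent selectivity factor.

the same everywhere: starting complex 23 mM
- Thursday's: incoming ligand 0.74 equiv (fed, over 3.0 h); leaving ligand 1 equiv; run made earlier; the fed solution adds 0.10 times the starting volume
- Sunday's: incoming ligand 1.7 equiv (fed, over 3.0 h); leaving ligand 1 equiv; run made earlier; the fed solution adds 0.10 times the starting volume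
- flask: incoming ligand 1.10 equiv (fed, over 3.0 h); leaving ligand 1.00 equiv; the fed solution adds 0.10 times the starting volume; time 15 h

- Thursday's (time / h: complex with one exchanged / %, starting complex / %): 2.00: 2.5, 95.7; 4.00: 7.2, 90.8; 6.00: 9.3, 83.6; 12.0: 10.3, 71.5
- Sunday's (time / h: complex with one exchanged / %, starting complex / %): 2.00: 6.0, 92.5; 4.00: 13.8, 80.4; 6.00: 13.6, 67.4; 12.0: 9.6, 48.2

(readings scatter by 1 percentage point)

* time up to 15 h at which complex with one exchanged stands highest
* the amount of complex with one exchanged, in percent of the starting complex charged, at that time
* earliest time at which at least nineteen twentieths of that best amount are there
* latest time at which they still are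

- amounts are per litre of the starting volume; all of the dose is in the solution fed

Thursday's run and Sunday's run look nearly the same, differing in the incoming ligand charged, yet Thursday's highest reading is 10.3% at 12.0 h and Sunday's is 13.8% at 4.00 h. You can see why in κ: Thursday's highest reading gives 6.94, and Sunday's, pooled over its two level readings at 4.00 h and 6.00 h, gives 5.39, so Sunday's run climbed higher because its loss stood lower against its gain.

If κ holds steady, dividing one rate by the other removes the clock, so the pace of the feed drops out, and integrating in closed form puts the top at κ raised to the power −κ/(κ − 1) of the charge. For Sunday's run that gives 12.6%, lower than its reading, so you should expect my figures to run low. Both runs charge the same leaving ligand, and two points test nothing, so I simply assume a straight line: κ equals 2.03 times leaving over incoming ligand charged, plus 4.20. For the flask this gives a loss ratio of 6.04 and a top of 11.6%.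

The forecast, higher than my figure, expects 12.2% at 8.3 h on a peak that “is very flat”, with the band asked for open from 5.6 h to 13.3 h.

The flask gives 12.6% at 7.57 h, with the band open from 5.69 h to 10.1 h, so the band closes earlier than the forecast said.

    starting complex + incoming ligand → leaving ligand + complex with one exchanged (k = 0.0456 /M/min)
    complex with one exchanged + incoming ligand → leaving ligand + complex with two exchanged (k = 0.135 /M/min)
    complex with two exchanged + incoming ligand → leaving ligand + complex with three exchanged (k = 0.0743 /M/min)
    leaving ligand + complex with one exchanged → side product (k = 0.0726 /M/min)

At the top of the flask the loss ratio stands at 5.80, a little under the 6.04 I reckoned. Now raise the leaving ligand to 4.00 equiv in a neighbouring flask, everything else as in the recipe: the same line, stretched to a charge neither run tried, gives κ of 11.6 and a top of 6.85%, and that neighbouring flask reaches 7.55%.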